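**Strategy.** Da‑ucane numbering is used throughout: C1 = methyl‑bearing ring‑fusion carbon, C4 = isopropyl carbinol, C5 = ring‑fusion CH, C6 = anisoate carbon, C10 = angelate carbon. The cyclopentane is not closed as such: the C6 oxygen next to the C5–H marks a pinacol‑type 1,2‑shift. In cis‑decalin mesylate 13 the quaternary C1 migrates from the C6 carbinol to C5 with loss of mesylate. In one operation the cyclohexane C1–C6 contracts to the cyclopentane C1–C5, the cyclohexene expands to the cycloheptene, C5 is set by inversion and the C6 ketone appears. The precursor is a Wieland–Miescher‑type octalindione: its enone carbonyl becomes the C4 carbinol (which directs β‑dihydroxylation of C5=C6), its saturated ketone becomes C10.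

Key step: step 9

Remark: the same atom numbers are kept for the decalin intermediates (ring A = C1‑C2‑C3‑C4‑C5‑C6, ring B = C1‑C6‑C7‑C8‑C9‑C10); β = face of the C1 methyl, α = the opposite face. 2,5‑Dimethylcyclohexane‑1,3‑dione is assumed not to be a reliable catalogue item and is made in step 1.

Step 1
Reactants: 1 5‑methylcyclohexane‑1,3‑dione
Product: 2 2,5‑dimethylcyclohexane‑1,3‑dione
Conditions: MeI, KOH, H2O–acetone, reflux
Reagents that add atoms: iodomethane, CI
Why: C‑alkylation of the cyclic β‑diketone enolate with methyl iodide is the standard way to 2‑alkylcyclohexane‑1,3‑diones and creates no stereocentre that survives.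

Step 2
Reactants: 2 2,5‑dimethylcyclohexane‑1,3‑dione; 3 methyl vinyl ketone
Product: 6 (8aS)‑3,8a‑dimethyl‑3,4,8,8a‑tetrahydronaphthalene‑1,6(2H,7H)‑dione as a mixture of C3 epimers, via Michael triketone 4 (not isolated), via bicyclic ketol 5 (not isolated)
Conditions: L‑proline (cat.), DMSO, 35 °C, one pot
Reagents that add atoms: none
Why: Robinson annulation in its Hajos–Parrish–Eder–Sauer–Wiechert form, in which the Michael adduct 4 is desymmetrised by a proline‑enamine aldol that picks one of the two enantiotopic ring carbonyls and should set the quaternary carbon as S, as L‑proline does for the parent Wieland–Miescher ketone, while the secondary methyl centre is erased in step 3.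

Step 3
Reactants: 6 (8aS)‑3,8a‑dimethyl‑3,4,8,8a‑tetrahydronaphthalene‑1,6(2H,7H)‑dione
Product: 7 (8aS)‑3,8a‑dimethyl‑8,8a‑dihydronaphthalene‑1,6(4H,7H)‑dione (bis‑enone: C4=O/C5=C6 and C10=O/C9=C8)
Conditions: IBX, DMSO–PhF, 65 °C
Reagents that add atoms: none
Why: IBX dehydrogenation of a ketone through its enol should act first on the saturated C10 ketone, which has one enolisable CH2 and a tertiary β‑hydrogen, whereas conversion of the ring‑A enone into a cross‑conjugated dienone needs more reagent and a higher temperature.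

Step 4
Reactants: 7 (8aS)‑3,8a‑dimethyl‑8,8a‑dihydronaphthalene‑1,6(4H,7H)‑dione
Product: 8 (6R,8aS)‑6‑hydroxy‑3,8a‑dimethyl‑6‑(propan‑2‑yl)‑6,7,8,8a‑tetrahydronaphthalen‑1(4H)‑one (4β‑hydroxy‑4α‑isopropyl; OH cis to the angular methyl)
Conditions: i‑PrMgCl, CeCl3, THF, −78 °C; aq. NH4Cl
Reagents that add atoms: isopropylmagnesium chloride, CC(C)[Mg]Cl
Why: Organocerium 1,2‑addition (Imamoto) should go to the unhindered ring‑A enone carbonyl and not to the neopentyl C10 carbonyl, and axial attack anti to the angular methyl, as in 1,2‑additions to steroidal 4‑en‑3‑ones, should give the 4β‑hydroxy‑4α‑isopropyl carbinol, the low basicity of the reagent sparing the doubly vinylogous C7 protons.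

Step 5
Reactants: 8 (6R,8aS)‑6‑hydroxy‑3,8a‑dimethyl‑6‑(propan‑2‑yl)‑6,7,8,8a‑tetrahydronaphthalen‑1(4H)‑one
Product: 10 4β,5β,6β‑trihydroxy‑4α‑isopropyl‑1β,8‑dimethyl‑cis‑decal‑8‑en‑10‑one (all three hydroxyls on the face of the C1 methyl), via TMEDA osmate ester 9 (not isolated)
Conditions: OsO4 (1.1 equiv), TMEDA, CH2Cl2, −78 °C; then ethylenediamine, rt
Reagents that add atoms: osmium tetroxide, O=[Os](=O)(=O)=O
Why: Donohoe's hydrogen‑bond‑directed dihydroxylation with the OsO4–TMEDA complex should deliver both oxygens to the electron‑rich C5=C6 bond syn to the C4 hydroxyl, that is on the β face against the usual anti preference, which sets C5 and C6 and creates the cis‑decalin, while the electron‑poor enone bond C8=C9 stays untouched.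

Step 6
Reactants: 10 4β,5β,6β‑trihydroxy‑4α‑isopropyl‑1β,8‑dimethyl‑cis‑decal‑8‑en‑10‑one
Product: 11 4β,6β‑dihydroxy‑4α‑isopropyl‑5β‑(methanesulfonyloxy)‑1β,8‑dimethyl‑cis‑decal‑8‑en‑10‑one
Conditions: MsCl, Et3N, CH2Cl2, −20 → 0 °C
Reagents that add atoms: methanesulfonyl chloride, CS(=O)(=O)Cl
Why: Sulfonylation through sulfene should occur only at the single secondary hydroxyl (C5), the two tertiary hydroxyls being inert at low temperature, and the resulting β‑mesylate is equatorial on ring A.

Step 7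
Reactants: 11 4β,6β‑dihydroxy‑4α‑isopropyl‑5β‑(methanesulfonyloxy)‑1β,8‑dimethyl‑cis‑decal‑8‑en‑10‑one
Product: 12 4α‑isopropyl‑5β‑(methanesulfonyloxy)‑1β,8‑dimethyl‑cis‑decal‑8‑ene‑4β,6β,10α‑triol
Conditions: NaBH4, CeCl3·7H2O, MeOH, −78 °C
Reagents that add atoms: none
Why: Luche 1,2‑reduction of the enone, in which C10 sits axially over ring A of the cis‑decalin (ring A chair with equatorial isopropyl) so that its α face is covered by the axial C5–H and C3–H, should take hydride from the convex β face and give the 10α‑alcohol, trans to the C1 methyl.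

Step 8
Reactants: 12 4α‑isopropyl‑5β‑(methanesulfonyloxy)‑1β,8‑dimethyl‑cis‑decal‑8‑ene‑4β,6β,10α‑triol
Product: 13 10α‑(allyloxycarbonyloxy)‑4α‑isopropyl‑5β‑(methanesulfonyloxy)‑1β,8‑dimethyl‑cis‑decal‑8‑ene‑4β,6β‑diol
Conditions: allyl chloroformate, pyridine, DMAP (cat.), CH2Cl2, 0 °C → rt
Reagents that add atoms: allyl chloroformate, C=CCOC(=O)Cl
Why: Acylation with a chloroformate under DMAP catalysis should take place at the only secondary hydroxyl, and the carbonate both removes the nucleophilicity of O10, which sits 1,3‑diaxial to C5 and could otherwise displace the mesylate to a bridged ether, and can later be taken off under neutral Pd(0) conditions.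

Step 9
Reactants: 13 10α‑(allyloxycarbonyloxy)‑4α‑isopropyl‑5β‑(methanesulfonyloxy)‑1β,8‑dimethyl‑cis‑decal‑8‑ene‑4β,6β‑diol
Product: 14 10α‑(allyloxycarbonyloxy)‑4β‑hydroxydauc‑8‑en‑6‑one (trans‑fused hydroazulenone: 1β‑CH3, 5α‑H, 4α‑isopropyl)
Conditions: LiClO4, CaCO3, THF, 50 °C
Reagents that add atoms: none
Why: Ionisation of the equatorial C5 mesylate is assisted by the antiperiplanar C6–C1 ring bond, so that C1 shifts from C6 to C5 while the C6 hydroxyl oxygen becomes the carbonyl (semipinacol, that is a pinacol‑type rearrangement of a cis‑1,2‑diol monosulfonate). The closest known reaction type is the rearrangement of cis‑decalin diol monosulfonates to hydroazulenones under buffered LiClO4 or base. Both rings arise from the same 1,2‑alkyl shift and not from a cyclisation: the cyclohexane C1‑C2‑C3‑C4‑C5‑C6 loses C6 and becomes the cyclopentane, and the cyclohexene gains C5 and becomes the cycloheptenone. C5 is set by inversion (C1 enters anti to the β‑mesylate, which leaves H5 α and gives the trans ring fusion), C1 migrates with retention, and C4 and C10 are untouched. The step needs C1 to migrate and not the equally antiperiplanar C3 (which the C4 carbinol could drive); the fully substituted C1, the relief of the 1,3‑diaxial strain of the cis‑decalin and the carbonate‑masked O10 should secure this. Neutral conditions should keep the β,γ‑enone and the aldol unit C4(OH)–C5–C6=O intact.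

Step 10
Reactants: 14 10α‑(allyloxycarbonyloxy)‑4β‑hydroxydauc‑8‑en‑6‑one
Product: 15 10α‑(allyloxycarbonyloxy)dauc‑8‑ene‑4β,6α‑diol
Conditions: SmI2, THF–MeOH, 0 °C
Reagents that add atoms: none
Why: Single‑electron reduction of the β‑hydroxy ketone (Keck‑type SmI2 reduction) should pass through a samarium ketyl/carbanion chelated to the C4 hydroxyl that settles with O–Sm on the open α face, so that the new C6–H lies on the methyl‑shielded β face and the thermodynamic 6α‑alcohol forms, as in dissolving‑metal reductions of 11‑oxo steroids to 11α‑ols, whereas a hydride reagent would attack the open face and give the 6β‑epimer.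

Step 11
Reactants: 15 10α‑(allyloxycarbonyloxy)dauc‑8‑ene‑4β,6α‑diol; 16 4‑methoxybenzoyl chloride
Product: 17 10α‑(allyloxycarbonyloxy)‑6α‑(4‑methoxybenzoyloxy)dauc‑8‑en‑4β‑ol
Conditions: pyridine, DMAP (cat.), CH2Cl2, rt
Reagents that add atoms: none
Why: DMAP‑catalysed acylation with the acid chloride should esterify the secondary 6α‑hydroxyl only, because the tertiary C4 hydroxyl does not react under these conditions and O10 is masked.

Step 12
Reactants: 17 10α‑(allyloxycarbonyloxy)‑6α‑(4‑methoxybenzoyloxy)dauc‑8‑en‑4β‑ol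
Product: 18 6α‑(4‑methoxybenzoyloxy)dauc‑8‑ene‑4β,10α‑diol
Conditions: Pd(PPh3)4 (cat.), morpholine, THF, rt
Reagents that add atoms: none
Why: Tsuji–Trost deallylation with morpholine as allyl scavenger, followed by loss of CO2, should free the C10 hydroxyl under neutral conditions that leave the anisoate, the tertiary alcohol and the trisubstituted alkene alone.

Step 13
Reactants: 18 6α‑(4‑methoxybenzoyloxy)dauc‑8‑ene‑4β,10α‑diol; 19 angelic acid [(Z)‑2‑methylbut‑2‑enoic acid]
Product: 21 10α‑angeloyloxy‑6α‑(4‑methoxybenzoyloxy)dauc‑8‑en‑4β‑ol (CNP0168729.1), via angelic mixed anhydride 20 (not isolated)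
Conditions: 19, 2,4,6‑Cl3C6H2COCl, Et3N, toluene, rt; then 18, 75 °C
Reagents that add atoms: none
Why: Yamaguchi esterification through the mixed 2,4,6‑trichlorobenzoic anhydride 20, run without DMAP, is the established way to angelates without Z to E isomerisation to the tiglate, and only the secondary allylic C10 hydroxyl should react since the C4 hydroxyl is tertiary.

**Compound list**

1 | 5‑methylcyclohexane‑1,3‑dione | CC1CC(=O)CC(=O)C1 | starting material
2 | 2,5‑dimethylcyclohexane‑1,3‑dione | CC1CC(=O)C(C)C(=O)C1 | intermediate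
3 | methyl vinyl ketone (but‑3‑en‑2‑one) | CC(=O)C=C | starting material
4 | 2,5‑dimethyl‑2‑(3‑oxobutyl)cyclohexane‑1,3‑dione (cis/trans) | CC(=O)CCC1(C)C(=O)CC(C)CC1=O | intermediate (not isolated)
5 | cis‑fused ketol, 4a‑hydroxy‑3,8a‑dimethyloctahydronaphthalene‑1,6‑dione (OH cis to 8a‑CH3, 8aS) | CC1CC(=O)[C@@]2(C)CCC(=O)C[C@@]2(O)C1 | intermediate (not isolated)
6 | (8aS)‑3,8a‑dimethyl‑3,4,8,8a‑tetrahydronaphthalene‑1,6(2H,7H)‑dione (C3 epimers) | CC1CC(=O)[C@@]2(C)CCC(=O)C=C2C1 | intermediate
7 | (8aS)‑3,8a‑dimethyl‑8,8a‑dihydronaphthalene‑1,6(4H,7H)‑dione | CC1=CC(=O)[C@@]2(C)CCC(=O)C=C2C1 | intermediate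
8 | (6R,8aS)‑6‑hydroxy‑3,8a‑dimethyl‑6‑(propan‑2‑yl)‑6,7,8,8a‑tetrahydronaphthalen‑1(4H)‑one | CC1=CC(=O)[C@@]2(C)CC[C@@](O)(C(C)C)C=C2C1 | intermediate
9 | cyclic osmate(VI) ester of the 5β,6β‑diol, TMEDA‑chelated | CC1=CC(=O)[C@@]2(C)CC[C@@](O)(C(C)C)[C@@H]3O[Os-2]4(=O)(=O)([N+](C)(C)CC[N+]4(C)C)O[C@]23C1 | intermediate (not isolated)
10 | 4β,5β,6β‑trihydroxy‑4α‑isopropyl‑1β,8‑dimethyl‑cis‑decal‑8‑en‑10‑one | CC1=CC(=O)[C@@]2(C)CC[C@@](O)(C(C)C)[C@H](O)[C@@]2(O)C1 | intermediate
11 | 5β‑mesylate of 10 | CC1=CC(=O)[C@@]2(C)CC[C@@](O)(C(C)C)[C@H](OS(C)(=O)=O)[C@@]2(O)C1 | intermediate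
12 | 4α‑isopropyl‑5β‑mesyloxy‑1β,8‑dimethyl‑cis‑decal‑8‑ene‑4β,6β,10α‑triol | CC1=C[C@@H](O)[C@@]2(C)CC[C@@](O)(C(C)C)[C@H](OS(C)(=O)=O)[C@@]2(O)C1 | intermediate
13 | 10α‑allyl carbonate of 12 | CC1=C[C@@H](OC(=O)OCC=C)[C@@]2(C)CC[C@@](O)(C(C)C)[C@H](OS(C)(=O)=O)[C@@]2(O)C1 | intermediate
14 | 10α‑(allyloxycarbonyloxy)‑4β‑hydroxydauc‑8‑en‑6‑one | C=CCOC(=O)O[C@@H]1C=C(C)CC(=O)[C@@H]2[C@]1(C)CC[C@@]2(O)C(C)C | intermediate
15 | 10α‑(allyloxycarbonyloxy)dauc‑8‑ene‑4β,6α‑diol | C=CCOC(=O)O[C@@H]1C=C(C)C[C@H](O)[C@@H]2[C@]1(C)CC[C@@]2(O)C(C)C | intermediate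
16 | 4‑methoxybenzoyl chloride | COc1ccc(cc1)C(Cl)=O | starting material
17 | 10α‑(allyloxycarbonyloxy)‑6α‑(4‑methoxybenzoyloxy)dauc‑8‑en‑4β‑ol | C=CCOC(=O)O[C@@H]1C=C(C)C[C@H](OC(=O)c2ccc(OC)cc2)[C@@H]2[C@]1(C)CC[C@@]2(O)C(C)C | intermediate
18 | 6α‑(4‑methoxybenzoyloxy)dauc‑8‑ene‑4β,10α‑diol | O[C@@H]1C=C(C)C[C@H](OC(=O)c2ccc(OC)cc2)[C@@H]2[C@]1(C)CC[C@@]2(O)C(C)C | intermediate
19 | angelic acid | C/C=C(/C)C(=O)O | starting material
20 | angelic 2,4,6‑trichlorobenzoic anhydride | C/C=C(/C)C(=O)OC(=O)c1c(Cl)cc(Cl)cc1Cl | intermediate (not isolated)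
21 | 10α‑angeloyloxy‑6α‑(4‑methoxybenzoyloxy)dauc‑8‑en‑4β‑ol | C/C=C(/C)C(=O)O[C@@H]1C=C(C)C[C@H](OC(=O)c2ccc(OC)cc2)[C@@H]2[C@]1(C)CC[C@@]2(O)C(C)C | target

**Step count and risks**

Total steps: 13. Longest linear sequence: 13 (fully linear from 1).

The three steps judged most likely to fail are steps 5, 7 and 10. The key step 9 is ranked below them because its reaction type is well precedented; its specific risk (C3 instead of C1 migration) is addressed in its Why line.

Step 5. The osmium reagent may ignore the hydrogen bond and add from the α face, anti to the angular methyl (poor facial selectivity), or react sluggishly at the hindered ring‑fusion alkene. The fallback sets out from 8 and comes back at 10: a Woodward cis‑hydroxylation (I2, AgOAc, AcOH, then wet AcOH) should place the iodonium ion on the open α face. Acetate then opens it at C6 from the β face, and the neighbouring acetoxy group displaces iodide at C5 with inversion, so both oxygens end on the β face in the hydroxy acetate F1. Mild methanolysis (K2CO3, MeOH, 0 °C) should give triol 10.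

Step 7. Hydride may be delivered from the concave face after all, because the convex face carries the C1 methyl next to the carbonyl, which would give the 10β‑epimer. The fallback sets out from 11 and comes back at 21, and sets C10 by SN2 inversion at the end instead of by face‑selective reduction. The 10β‑alcohol F2 would be carried through the same operations: allyl chloroformate to the carbonate F3, the LiClO4/CaCO3 shift to the ketone F4, SmI2 to the 6α‑alcohol F5, acylation with 16 to the anisoate F6, and Pd(0)/morpholine to the 10β‑alcohol F7. A Mitsunobu esterification of F7 with angelic acid 19 (PPh3, DIAD, toluene) should then give 21 with inversion at C10; the carboxylate enters on the α face anti to the C1 methyl, and C1 carries no hydrogen for elimination.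

Step 10. Hydrogen may be delivered to C6 from the open α face (kinetic course), giving the 6β‑alcohol, or the allylic carbonate may be lost under the reducing conditions. The fallback sets out from 14 and comes back at 17: a deliberate kinetic hydride reduction (NaBH4, MeOH, −40 °C) should give the 6β‑alcohol F8 by attack anti to the C1 methyl. Mitsunobu esterification with 4‑methoxybenzoic acid (PPh3, DIAD, toluene) should then install the anisoate with inversion from the open face and give 17 directly.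

Further compounds
F1 | step 5 | 5β‑acetoxy‑4β,6β‑dihydroxy‑4α‑isopropyl‑1β,8‑dimethyl‑cis‑decal‑8‑en‑10‑one | CC1=CC(=O)[C@@]2(C)CC[C@@](O)(C(C)C)[C@H](OC(C)=O)[C@@]2(O)C1
F2 | step 7 | 4α‑isopropyl‑5β‑mesyloxy‑1β,8‑dimethyl‑cis‑decal‑8‑ene‑4β,6β,10β‑triol | CC1=C[C@H](O)[C@@]2(C)CC[C@@](O)(C(C)C)[C@H](OS(C)(=O)=O)[C@@]2(O)C1
F3 | step 7 | 10β‑allyl carbonate of F2 | CC1=C[C@H](OC(=O)OCC=C)[C@@]2(C)CC[C@@](O)(C(C)C)[C@H](OS(C)(=O)=O)[C@@]2(O)C1
F4 | step 7 | 10β‑(allyloxycarbonyloxy)‑4β‑hydroxydauc‑8‑en‑6‑one | C=CCOC(=O)O[C@H]1C=C(C)CC(=O)[C@@H]2[C@]1(C)CC[C@@]2(O)C(C)C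
F5 | step 7 | 10β‑(allyloxycarbonyloxy)dauc‑8‑ene‑4β,6α‑diol | C=CCOC(=O)O[C@H]1C=C(C)C[C@H](O)[C@@H]2[C@]1(C)CC[C@@]2(O)C(C)C
F6 | step 7 | 10β‑(allyloxycarbonyloxy)‑6α‑(4‑methoxybenzoyloxy)dauc‑8‑en‑4β‑ol | C=CCOC(=O)O[C@H]1C=C(C)C[C@H](OC(=O)c2ccc(OC)cc2)[C@@H]2[C@]1(C)CC[C@@]2(O)C(C)C
F7 | step 7 | 6α‑(4‑methoxybenzoyloxy)dauc‑8‑ene‑4β,10β‑diol | O[C@H]1C=C(C)C[C@H](OC(=O)c2ccc(OC)cc2)[C@@H]2[C@]1(C)CC[C@@]2(O)C(C)C
F8 | step 10 | 10α‑(allyloxycarbonyloxy)dauc‑8‑ene‑4β,6β‑diol | C=CCOC(=O)O[C@@H]1C=C(C)C[C@@H](O)[C@@H]2[C@]1(C)CC[C@@]2(O)C(C)C
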